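## Analysis of the target

The target 18 is a 1,4-naphthoquinone. Ring A is a benzene ring with methoxy groups on C5, C6 and C8 and one hydrogen on C7. Ring B is the quinone ring, with carbonyls at C1 and C4, a free hydroxyl on C2 and a (2S)-2-acetoxypropyl chain on C3. The only stereocentre is the acetoxy-bearing carbon of the chain; it is (S), it is insulated from the ring by a methylene group and has no partner, so it can be bought, provided no later step makes its oxygen a leaving group. The sensitive groups are the 2-hydroxyquinone (a vinylogous carboxylic acid, acidic and easily O-acylated), the base-labile secondary acetate, the methoxy groups on C5 and C8 peri to the carbonyls (cleaved by strong Lewis acids), and the para-dimethoxy pattern C5/C8, which a strong oxidant could turn into a second quinone. The difficulty is regiochemical and protective, not stereochemical: ring A is unsymmetrical, so the hydroxyl must lie on the C8 side and the chain on the C5 side, and the two hydroxyls of the molecule must be told apart so that only one is acetylated. The strategy rests on C1 to C4 of ring B: four contiguous carbons bearing O, O, C and O are the four carbons of a squaric ester in which one alkoxy group is replaced by the chain, and C8a and C4a are the ipso carbon and the single free ortho carbon of a 2,4,5-trimethoxyphenyl group.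

## Retrosynthetic reasoning

**18 from 17.** The last bond cut is the O–tert-butyl bond at C2, leading back to 2-tert-butoxy-3-[(2S)-2-acetoxypropyl]-5,6,8-trimethoxy-1,4-naphthoquinone 17. The C2 hydroxyl is released last because the free hydroxyquinone is acidic and acylable, and because it could not be kept free while the chain hydroxyl is acetylated. The forward step must remove a tert-butyl vinylogous ester with acid while three aryl methyl ethers and a secondary acetate stay intact.

**17 from 16 from 15.** The acetate is traced to the alcohol 16 and then to the silyl ether 15 (the corresponding 2-tert-butoxyquinones). Only O–acyl and O–Si bonds are changed, so the (S) carbon is never touched. An acetate cannot be carried earlier because an aryllithium is used upstream. A silyl ether is chosen because it is removed by fluoride while the tert-butyl group waits for acid.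

**15 from 14.** The quinone is an oxidation-level adjustment of naphthalene-1,4-diol 14, which is the direct product of the ring-forming step. A mild two-electron oxidant is needed so that ring A is not attacked.

**14 from 11 (key disconnection).** The C4–C4a bond is cut, which opens ring B, and C4 is reconnected to C1 to give the 4-aryl-4-hydroxycyclobutenone 11. This bond is chosen because it joins a ring B carbon to the only unsubstituted ortho carbon of the aryl group, so ring A can be bought whole and all four ring B carbons arrive with their substituents already in place. The forward reaction must open the four-membered ring and close the six-membered one without losing the tert-butyl and silyl groups.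

**11 from 8 and 9.** The C1–C8a bond (carbinol carbon to aryl ipso carbon) is cut, giving cyclobutenedione 8 and the aryllithium 10 derived from 1-bromo-2,4,5-trimethoxybenzene 9. The forward addition must pick one of the two carbonyls of 8. The one next to the tert-butoxy carbon is ketone-like; the other is the deactivated end of a vinylogous ester. This difference decides on which side of ring A the hydroxyl and the chain will lie.

**8 from 6 from 5 from 2 and 1.** Dione 8 is the unmasked form of the squarate adduct 6, the silyl ether of diol 5. Cutting the bond between the ring carbon (future C3) and the side-chain CH2 leads to di-tert-butyl squarate 2 and a three-carbon nucleophile. A β-oxygenated alkyllithium would normally eliminate, so the oxygen is carried as its lithium alkoxide in dianion 4, made from (S)-1-chloropropan-2-ol 1 through alkoxide 3. The squarate is symmetrical, so this first addition raises no selectivity question, and the stereocentre comes with 1.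

## Alternatives that were turned down

**Alternative 1:** Lactone-to-carbocycle rearrangement.
- Disconnection: the C3–C4 bond of ring B, leading to the enol lactone A2, 3-[(3S)-3-(tert-butyldimethylsilyloxy)butylidene]-5,7,8-trimethoxyisochromene-1,4-dione.
- Forward key step: NaOCH3 opens the lactone to a methyl ester and the enolate of a 1,2-diketone; the enolate carbon is acylated by the ester and ring B closes directly as the hydroxyquinone A1, 2-hydroxy-3-[(2S)-2-(tert-butyldimethylsilyloxy)propyl]-5,6,8-trimethoxy-1,4-naphthoquinone.
- For: the ring closes at the final oxidation level, at ambient temperature, with no oxidant and no protecting group on the C2 oxygen. On these points it is stronger than the chosen route.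
- Against: A2 needs a pentasubstituted benzene in which two different carbonyl carbons sit ortho to each other in a fixed orientation (lactone carbonyl next to the future C5 methoxy, ketone next to the future C8 methoxy). The regiochemical problem is therefore only moved into a longer preparation of A2. The basic conditions also exclude the acetate, and A1 has a free acidic C2 hydroxyl beside the protected chain oxygen, so the later acetylation has to discriminate two hydroxyls.
- Comparison: the chosen strategy offers in its place three commercial building blocks, regiochemistry decided by the order of two additions, and a C2 oxygen that stays masked until the acetate is in place.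

**Alternative 2:** Chromium carbene benzannulation.
- Disconnection: C1–C2, C3–C4 and C4–C4a, leading to the aryl(methoxy)carbene complex of zerovalent chromium A4 (pentacarbonyl[methoxy(2,4,5-trimethoxyphenyl)methylidene]chromium, obtainable from aryllithium 10 and Cr(CO)6) and the alkyne A5, (2S)-pent-4-yn-2-yl acetate.
- Forward key step: A4, A5 and one CO ligand combine to the 4-methoxy-1-naphthol A3, (2S)-1-(1-hydroxy-4,5,7,8-tetramethoxynaphthalen-2-yl)propan-2-yl acetate.
- For: three bonds form in one step, the terminal alkyne places the chain reliably next to the phenol carbon, and the acetate is carried from the start. On bond count per step and on side-chain protecting groups it is stronger than the chosen route.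
- Against: in A3 the carbon that becomes C2 of the target carries hydrogen, so the hydroxyl must be introduced after quinone formation, under oxidising or basic conditions that endanger the acetate. The oxidation of A3 must also distinguish ring B (1-hydroxy-4-methoxy) from ring A (5,8-dimethoxy), both para-dioxygenated. The ortho methoxy group of the aryl can chelate chromium after CO loss and divert the reaction, and the metal is used in stoichiometric amount.
- Comparison: the chosen strategy delivers C2 with its oxygen already attached and needs only a mild Ag2O oxidation that cannot touch ring A.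

**Alternative 3:** Ring A by cycloaddition.
- Disconnection: C4a–C5 and C8–C8a, leading to the diene A7, 1,3,4-trimethoxy-1-(trimethylsilyloxy)buta-1,3-diene, and the quinone A8, 2-methoxy-3-[(2S)-2-(tert-butyldimethylsilyloxy)propyl]-1,4-benzoquinone.
- Forward key step: A7 adds across the unsubstituted double bond of A8; enolization, loss of methanol and air oxidation give A6, 8-hydroxy-2,5,6-trimethoxy-3-[(2S)-2-(tert-butyldimethylsilyloxy)propyl]-1,4-naphthoquinone.
- For: the ring-forming step runs well below 110 °C and uses no organolithium on a delicate electrophile. On mildness it is stronger than the chosen route.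
- Against: the orientation depends on matching the more nucleophilic terminus of A7 with the quinone carbon β to the more electrophilic carbonyl of A8. The two carbonyls differ only through a methoxy versus an alkyl group on the far double bond, which is a bias and not a structural lock; the wrong orientation would exchange the C5 and C8 oxygen pattern. A6 still needs methylation of the chelated C8 hydroxyl and basic hydrolysis of the C2 methyl vinylogous ester, which again forbids an early acetate and leaves two hydroxyls to tell apart. A7 and A8 each need several steps.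
- Comparison: the chosen strategy fixes the orientation through the single free ortho position and uses a tert-butyl group that comes off with acid at the very end.

Key step: step 5

## Route

Remark: the ring carbinol carbon formed in steps 1 and 4 is not controlled; 5, 6, 7 and 11 are taken as mixtures of two epimers, which converge because that carbon becomes trigonal in steps 3 and 5.

**Step 1**
Reactants: 1 (S)-1-chloropropan-2-ol; 2 di-tert-butyl squarate
Product: 5 2,3-di-tert-butoxy-4-hydroxy-4-[(2S)-2-hydroxypropyl]cyclobut-2-en-1-one (two epimers at the ring carbinol carbon), via lithium (2S)-1-chloropropan-2-olate 3 (not isolated), via lithium (2S)-1-lithiopropan-2-olate 4 (not isolated)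
Conditions: 1, n-BuLi (1 equiv), THF, −78 °C; LiC10H8 (2 equiv), −78 °C; added by cannula to 2, THF, −78 °C; sat. aq NH4Cl, −78 °C to rt
Reagents that add atoms: none
Why: Deprotonation followed by two-electron reductive lithiation of the C–Cl bond should give the β-oxido alkyllithium 4, whose lithium alkoxide is a poor leaving group at −78 °C; its 1,2-addition to one of the two equivalent carbonyls of 2 is the usual organolithium–squarate addition. The (S) carbon is the alkoxide carbon of 1 and is not involved.

**Step 2**
Reactants: 5 2,3-di-tert-butoxy-4-hydroxy-4-[(2S)-2-hydroxypropyl]cyclobut-2-en-1-one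
Product: 6 2,3-di-tert-butoxy-4-[(2S)-2-(tert-butyldimethylsilyloxy)propyl]-4-hydroxycyclobut-2-en-1-one
Conditions: TBSCl, imidazole, DMF, 0 °C to rt
Reagents that add atoms: tert-butyldimethylsilyl chloride, CC(C)(C)[Si](C)(C)Cl
Why: Standard silylation; the secondary hydroxyl should react while the hindered tertiary ring carbinol does not under these conditions. The silyl ether is needed because the next two steps use an anhydride and an aryllithium.

**Step 3**
Reactants: 6 2,3-di-tert-butoxy-4-[(2S)-2-(tert-butyldimethylsilyloxy)propyl]-4-hydroxycyclobut-2-en-1-one
Product: 8 3-tert-butoxy-4-[(2S)-2-(tert-butyldimethylsilyloxy)propyl]cyclobut-3-ene-1,2-dione, via tertiary trifluoroacetate 7 (not isolated)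
Conditions: (CF3CO)2O, pyridine, CH2Cl2, −78 to 0 °C; aq NaHCO3
Reagents that add atoms: none
Why: Trifluoroacetylation makes the tertiary oxygen a leaving group; ionization gives a cyclobutenyl cation stabilized by both tert-butoxy groups, and loss of the tert-butyl group from the oxocarbenium carbon next to the carbonyl gives the 1,2-dione (the known squarate-adduct to cyclobutenedione rearrangement). Pyridine buffers the acid so that the remaining vinylogous tert-butyl ester and the silyl ether should survive.

**Step 4**
Reactants: 8 3-tert-butoxy-4-[(2S)-2-(tert-butyldimethylsilyloxy)propyl]cyclobut-3-ene-1,2-dione; 9 1-bromo-2,4,5-trimethoxybenzene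
Product: 11 3-tert-butoxy-2-[(2S)-2-(tert-butyldimethylsilyloxy)propyl]-4-hydroxy-4-(2,4,5-trimethoxyphenyl)cyclobut-2-en-1-one (two epimers at the ring carbinol carbon), via (2,4,5-trimethoxyphenyl)lithium 10 (not isolated)
Conditions: 9, n-BuLi, THF, −78 °C; then 8, THF, −78 °C; sat. aq NH4Cl
Reagents that add atoms: none
Why: Bromine–lithium exchange gives 10, which should add 1,2 to the ketone-like carbonyl of 8 (the one next to the tert-butoxy carbon), because the other carbonyl is the deactivated end of the vinylogous ester. This is the standard second addition of the squarate sequence, and it places the future C1 next to the oxygen-bearing carbon and the future C4 next to the chain.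

**Step 5**
Reactants: 11 3-tert-butoxy-2-[(2S)-2-(tert-butyldimethylsilyloxy)propyl]-4-hydroxy-4-(2,4,5-trimethoxyphenyl)cyclobut-2-en-1-one
Product: 14 2-tert-butoxy-3-[(2S)-2-(tert-butyldimethylsilyloxy)propyl]-5,6,8-trimethoxynaphthalene-1,4-diol, via aryl vinylketene 12 (not isolated), via 4aH-dienone 13 (not isolated)
Conditions: toluene (degassed), 110 °C, Ar
Reagents that add atoms: none
Why: Heating should open the strained cyclobutenone by a conrotatory 4π electrocyclic cleavage of the bond between the carbonyl carbon and the carbinol carbon, giving aryl vinylketene 12. Donor substituents on the sp3 carbon rotate outward, so the hydroxyl turns away and the aryl group turns inward, next to the ketene carbon. A 6π electrocyclization of the ketene C=C, the enol C=C and one arene C=C then joins the ketene carbon (C4) to the free ortho carbon (C4a) and closes ring B as a six-membered ring in dienone 13; a proton shift from C4a to the C4 oxygen restores ring A and gives 14. The closest known reaction type is the thermal rearrangement of 4-aryl-4-hydroxycyclobutenones to 1,4-naphthohydroquinones (Moore rearrangement). No stereocentre is created: the carbinol carbon becomes trigonal, C4a is tetrahedral only in 13, and the (S) carbon of the chain is remote from every bond that moves. Three selectivities are needed: outward rotation of the hydroxyl, secured by the electronic preference of donors; the order of substituents around C2, C3 and C4, already fixed in 11 because the ketene carbon is the one bonded to the alkyl-bearing carbon; and closure at the hydrogen-bearing ortho carbon and not at the methoxy-bearing one, favoured because that position is less hindered and only its adduct can aromatize by a simple proton shift. Air is excluded because 14 is an electron-rich hydroquinone, and neutral toluene at 110 °C should leave the tert-butyl and silyl ethers intact.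

**Step 6**
Reactants: 14 2-tert-butoxy-3-[(2S)-2-(tert-butyldimethylsilyloxy)propyl]-5,6,8-trimethoxynaphthalene-1,4-diol
Product: 15 2-tert-butoxy-3-[(2S)-2-(tert-butyldimethylsilyloxy)propyl]-5,6,8-trimethoxy-1,4-naphthoquinone
Conditions: Ag2O, MgSO4, Et2O, rt
Reagents that add atoms: none
Why: Two-electron oxidation of a 1,4-hydroquinone to the quinone; Ag2O is mild enough to leave the para-dimethoxy pattern of ring A untouched, which a tetravalent cerium oxidant might not.

**Step 7**
Reactants: 15 2-tert-butoxy-3-[(2S)-2-(tert-butyldimethylsilyloxy)propyl]-5,6,8-trimethoxy-1,4-naphthoquinone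
Product: 16 2-tert-butoxy-3-[(2S)-2-hydroxypropyl]-5,6,8-trimethoxy-1,4-naphthoquinone
Conditions: HF·pyridine, pyridine, THF, 0 °C to rt
Reagents that add atoms: none
Why: Fluoride cleavage of a secondary silyl ether at the Si–O bond, so the stereocentre is retained; excess pyridine keeps the medium too weakly acidic to ionize the tert-butyl vinylogous ester.

**Step 8**
Reactants: 16 2-tert-butoxy-3-[(2S)-2-hydroxypropyl]-5,6,8-trimethoxy-1,4-naphthoquinone
Product: 17 2-tert-butoxy-3-[(2S)-2-acetoxypropyl]-5,6,8-trimethoxy-1,4-naphthoquinone
Conditions: Ac2O, pyridine, 4-(dimethylamino)pyridine (cat.), CH2Cl2, 0 °C to rt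
Reagents that add atoms: acetic anhydride, CC(=O)OC(C)=O
Why: Nucleophile-catalysed acylation of a secondary alcohol; the C2 oxygen is still a tert-butyl ether, so only one hydroxyl is available, and the configuration is retained.

**Step 9**
Reactants: 17 2-tert-butoxy-3-[(2S)-2-acetoxypropyl]-5,6,8-trimethoxy-1,4-naphthoquinone
Product: 18 2-hydroxy-3-[(2S)-2-acetoxypropyl]-5,6,8-trimethoxy-1,4-naphthoquinone (CNP0321270.1)
Conditions: CF3CO2H, CH2Cl2, 0 °C
Reagents that add atoms: none
Why: Acidolysis of a tert-butyl vinylogous ester by loss of the tert-butyl cation as the alkene; aryl methyl ethers, the quinone and the secondary acetate are stable to CF3CO2H at 0 °C.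

## Compound list

1 | (S)-1-chloropropan-2-ol | C[C@H](O)CCl | starting material
2 | di-tert-butyl squarate (3,4-di-tert-butoxycyclobut-3-ene-1,2-dione) | O=C1C(=O)C(OC(C)(C)C)=C1OC(C)(C)C | starting material
3 | lithium (2S)-1-chloropropan-2-olate | C[C@H]([O-])CCl.[Li+] | intermediate
4 | lithium (2S)-1-lithiopropan-2-olate | C[C@H](O[Li])C[Li] | intermediate
5 | 2,3-di-tert-butoxy-4-hydroxy-4-[(2S)-2-hydroxypropyl]cyclobut-2-en-1-one (two epimers at the ring carbinol carbon) | C[C@H](O)CC1(O)C(OC(C)(C)C)=C(OC(C)(C)C)C1=O | intermediate
6 | 2,3-di-tert-butoxy-4-[(2S)-2-(tert-butyldimethylsilyloxy)propyl]-4-hydroxycyclobut-2-en-1-one | C[C@H](O[Si](C)(C)C(C)(C)C)CC1(O)C(OC(C)(C)C)=C(OC(C)(C)C)C1=O | intermediate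
7 | 2,3-di-tert-butoxy-1-[(2S)-2-(tert-butyldimethylsilyloxy)propyl]-4-oxocyclobut-2-en-1-yl trifluoroacetate | C[C@H](O[Si](C)(C)C(C)(C)C)CC1(OC(=O)C(F)(F)F)C(OC(C)(C)C)=C(OC(C)(C)C)C1=O | intermediate
8 | 3-tert-butoxy-4-[(2S)-2-(tert-butyldimethylsilyloxy)propyl]cyclobut-3-ene-1,2-dione | C[C@H](O[Si](C)(C)C(C)(C)C)CC1=C(OC(C)(C)C)C(=O)C1=O | intermediate
9 | 1-bromo-2,4,5-trimethoxybenzene | COc1cc(OC)c(Br)cc1OC | starting material
10 | (2,4,5-trimethoxyphenyl)lithium | [Li]c1cc(OC)c(OC)cc1OC | intermediate
11 | 3-tert-butoxy-2-[(2S)-2-(tert-butyldimethylsilyloxy)propyl]-4-hydroxy-4-(2,4,5-trimethoxyphenyl)cyclobut-2-en-1-one (two epimers at the ring carbinol carbon) | O=C1C(C[C@H](C)O[Si](C)(C)C(C)(C)C)=C(OC(C)(C)C)C1(O)c1cc(OC)c(OC)cc1OC | intermediate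
12 | aryl vinylketene: (3Z)-3-tert-butoxy-2-[(2S)-2-(tert-butyldimethylsilyloxy)propyl]-4-hydroxy-4-(2,4,5-trimethoxyphenyl)buta-1,3-dien-1-one | O=C=C(C[C@H](C)O[Si](C)(C)C(C)(C)C)/C(OC(C)(C)C)=C(/O)c1cc(OC)c(OC)cc1OC | intermediate
13 | 2-tert-butoxy-3-[(2S)-2-(tert-butyldimethylsilyloxy)propyl]-1-hydroxy-5,6,8-trimethoxy-4aH-naphthalen-4-one | O=C1C(C[C@H](C)O[Si](C)(C)C(C)(C)C)=C(OC(C)(C)C)C(O)=C2C(OC)=CC(OC)=C(OC)C12 | intermediate
14 | 2-tert-butoxy-3-[(2S)-2-(tert-butyldimethylsilyloxy)propyl]-5,6,8-trimethoxynaphthalene-1,4-diol | COc1cc(OC)c2c(c1OC)c(O)c(C[C@H](C)O[Si](C)(C)C(C)(C)C)c(OC(C)(C)C)c2O | intermediate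
15 | 2-tert-butoxy-3-[(2S)-2-(tert-butyldimethylsilyloxy)propyl]-5,6,8-trimethoxy-1,4-naphthoquinone | COc1cc(OC)c2c(c1OC)C(=O)C(C[C@H](C)O[Si](C)(C)C(C)(C)C)=C(OC(C)(C)C)C2=O | intermediate
16 | 2-tert-butoxy-3-[(2S)-2-hydroxypropyl]-5,6,8-trimethoxy-1,4-naphthoquinone | COc1cc(OC)c2c(c1OC)C(=O)C(C[C@H](C)O)=C(OC(C)(C)C)C2=O | intermediate
17 | 2-tert-butoxy-3-[(2S)-2-acetoxypropyl]-5,6,8-trimethoxy-1,4-naphthoquinone | COc1cc(OC)c2c(c1OC)C(=O)C(C[C@H](C)OC(C)=O)=C(OC(C)(C)C)C2=O | intermediate
18 | 2-hydroxy-3-[(2S)-2-acetoxypropyl]-5,6,8-trimethoxy-1,4-naphthoquinone | COc1cc(OC)c2c(c1OC)C(=O)C(C[C@H](C)OC(C)=O)=C(O)C2=O | target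

## Step count and least certain steps

Total: 9 steps. Longest linear sequence: 9 steps (from 1 and 2 to 18). Aryllithium 10 is made from commercial 9 in the flask of step 4, so the aryl branch adds no step.

**Step 5 (key step).** The most likely failure is thermal fragmentation of the tert-butyl ether (loss of the alkene) at the temperature that ring opening needs, which would unmask the C2 oxygen early and remove the differentiation on which the endgame depends. A smaller risk is partial closure onto the methoxy-bearing ortho carbon. The fallback sets out from 11 and returns at 18; it gives up the tert-butyl group on purpose and moves the discrimination of the two hydroxyls to the last step. Compound 11 is heated in p-xylene at 138 °C, and the cooled solution is stirred with CF3CO2H and then with Ag2O in air to give 2-hydroxy-3-[(2S)-2-(tert-butyldimethylsilyloxy)propyl]-5,6,8-trimethoxy-1,4-naphthoquinone F1. Aqueous HF in CH3CN removes the silyl group to give 2-hydroxy-3-[(2S)-2-hydroxypropyl]-5,6,8-trimethoxy-1,4-naphthoquinone F2. Ac2O and pyridine acetylate both hydroxyls to 2-acetoxy-3-[(2S)-2-acetoxypropyl]-5,6,8-trimethoxy-1,4-naphthoquinone F3. NaHCO3 in CH3OH at 0 °C should then remove only the C2 acetate, which is a vinylogous anhydride and far more labile than the secondary alkyl acetate, giving 18.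

**Step 1.** What may go wrong is electron transfer from residual radical anion to the electron-poor squarate, β-elimination of the dianion if the temperature rises, and attack of the side-chain alkoxide on the ring before the quench. The fallback sets out from 1 and returns at 4; it replaces the reductive lithiation by a polar halogen–metal exchange, so that no radical anion is present. Finkelstein exchange (NaI, acetone, reflux) should give (S)-1-iodopropan-2-ol F4, which is deprotonated with n-BuLi (1 equiv) and exchanged with t-BuLi (2 equiv) in Et2O at −78 °C to give 4.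

**Step 3.** The risk is over-acidolysis, that is loss of the second tert-butyl group from the vinylogous ester during or after the rearrangement. The fallback sets out from 6 and returns at 8. The acidolysis is driven to completion with CF3CO2H in CH2Cl2 at 0 °C to give 3-hydroxy-4-[(2S)-2-(tert-butyldimethylsilyloxy)propyl]cyclobut-3-ene-1,2-dione F5. This vinylogous acid is then re-esterified with tert-butyl 2,2,2-trichloroacetimidate in CH2Cl2 and cyclohexane; the two oxygens of its anion are equivalent, so a single ester, 8, should result.

**Step 7.** The risk is loss of the tert-butyl group under the fluoride conditions, or attack of the freed hydroxyl on C2 with displacement of tert-butoxide and closure of a dihydrofuran on the quinone. The fallback sets out from 11 and returns at 17; it moves the silyl-to-acetyl exchange in front of the ring expansion, where the same cyclization would have to form a strained bicyclic alkene. Bu4NF buffered with AcOH in THF at 0 °C should give 3-tert-butoxy-4-hydroxy-2-[(2S)-2-hydroxypropyl]-4-(2,4,5-trimethoxyphenyl)cyclobut-2-en-1-one F6. Ac2O and pyridine without an acylation catalyst acetylate only the secondary hydroxyl, giving (2S)-1-[2-tert-butoxy-3-hydroxy-4-oxo-3-(2,4,5-trimethoxyphenyl)cyclobut-1-en-1-yl]propan-2-yl acetate F7. Heating in degassed toluene at 110 °C gives (2S)-1-(3-tert-butoxy-1,4-dihydroxy-5,7,8-trimethoxynaphthalen-2-yl)propan-2-yl acetate F8, and Ag2O oxidation gives 17.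

## Further compounds

F1 | step 5 | 2-hydroxy-3-[(2S)-2-(tert-butyldimethylsilyloxy)propyl]-5,6,8-trimethoxy-1,4-naphthoquinone | COc1cc(OC)c2c(c1OC)C(=O)C(C[C@H](C)O[Si](C)(C)C(C)(C)C)=C(O)C2=O
F2 | step 5 | 2-hydroxy-3-[(2S)-2-hydroxypropyl]-5,6,8-trimethoxy-1,4-naphthoquinone | COc1cc(OC)c2c(c1OC)C(=O)C(C[C@H](C)O)=C(O)C2=O
F3 | step 5 | 2-acetoxy-3-[(2S)-2-acetoxypropyl]-5,6,8-trimethoxy-1,4-naphthoquinone | COc1cc(OC)c2c(c1OC)C(=O)C(C[C@H](C)OC(C)=O)=C(OC(C)=O)C2=O
F4 | step 1 | (S)-1-iodopropan-2-ol | C[C@H](O)CI
F5 | step 3 | 3-hydroxy-4-[(2S)-2-(tert-butyldimethylsilyloxy)propyl]cyclobut-3-ene-1,2-dione | C[C@H](O[Si](C)(C)C(C)(C)C)CC1=C(O)C(=O)C1=O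
F6 | step 7 | 3-tert-butoxy-4-hydroxy-2-[(2S)-2-hydroxypropyl]-4-(2,4,5-trimethoxyphenyl)cyclobut-2-en-1-one | O=C1C(C[C@H](C)O)=C(OC(C)(C)C)C1(O)c1cc(OC)c(OC)cc1OC
F7 | step 7 | (2S)-1-[2-tert-butoxy-3-hydroxy-4-oxo-3-(2,4,5-trimethoxyphenyl)cyclobut-1-en-1-yl]propan-2-yl acetate | O=C1C(C[C@H](C)OC(C)=O)=C(OC(C)(C)C)C1(O)c1cc(OC)c(OC)cc1OC
F8 | step 7 | (2S)-1-(3-tert-butoxy-1,4-dihydroxy-5,7,8-trimethoxynaphthalen-2-yl)propan-2-yl acetate | COc1cc(OC)c2c(c1OC)c(O)c(C[C@H](C)OC(C)=O)c(OC(C)(C)C)c2O
A1 | alternative 1 | 2-hydroxy-3-[(2S)-2-(tert-butyldimethylsilyloxy)propyl]-5,6,8-trimethoxy-1,4-naphthoquinone | COc1cc(OC)c2c(c1OC)C(=O)C(C[C@H](C)O[Si](C)(C)C(C)(C)C)=C(O)C2=O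
A2 | alternative 1 | 3-[(3S)-3-(tert-butyldimethylsilyloxy)butylidene]-5,7,8-trimethoxyisochromene-1,4-dione | COc1cc(OC)c2c(c1OC)C(=O)OC(=CC[C@H](C)O[Si](C)(C)C(C)(C)C)C2=O
A3 | alternative 2 | (2S)-1-(1-hydroxy-4,5,7,8-tetramethoxynaphthalen-2-yl)propan-2-yl acetate | COc1cc(OC)c2c(OC)cc(C[C@H](C)OC(C)=O)c(O)c2c1OC
A4 | alternative 2 | pentacarbonyl[methoxy(2,4,5-trimethoxyphenyl)methylidene]chromium | COC(=[Cr](=C=O)(=C=O)(=C=O)(=C=O)=C=O)c1cc(OC)c(OC)cc1OC
A5 | alternative 2 | (2S)-pent-4-yn-2-yl acetate | C#CC[C@H](C)OC(C)=O
A6 | alternative 3 | 8-hydroxy-2,5,6-trimethoxy-3-[(2S)-2-(tert-butyldimethylsilyloxy)propyl]-1,4-naphthoquinone | COc1cc(O)c2c(c1OC)C(=O)C(C[C@H](C)O[Si](C)(C)C(C)(C)C)=C(OC)C2=O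
A7 | alternative 3 | 1,3,4-trimethoxy-1-(trimethylsilyloxy)buta-1,3-diene | COC=C(OC)C=C(OC)O[Si](C)(C)C
A8 | alternative 3 | 2-methoxy-3-[(2S)-2-(tert-butyldimethylsilyloxy)propyl]-1,4-benzoquinone | COC1=C(C[C@H](C)O[Si](C)(C)C(C)(C)C)C(=O)C=CC1=O
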